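## The problem

The target, 2-(3,5-dihydroxy-4-methoxyphenyl)-3,5,8-trihydroxy-7-methoxy-4H-chromen-4-one (23), is a flavonol: a benzo-fused 4-pyranone (rings A and C) with ring B at C2 and an enolic hydroxyl at C3. It has no stereocentre, so nothing has to be set or relayed; the difficulty is entirely regiochemical. Ring A is oxygenated at every position except C6, and each oxygen is different: O1 at C8a, free OH at C8, OMe at C7, free OH at C5. Two oxygens (on C5 and C8a) flank C4a, and only the C8a oxygen may enter ring C; if the C5 oxygen closes the ring, the isomeric 5,6,7-oxygenated flavone results. The same isomer forms when ring C opens under hot acid with 5-OH free (Wessely–Moser rearrangement), so late ether cleavage by strong acid is excluded. C5–OH and C8–OH are para to each other (a hydroquinone), and with the 3-hydroxy enone they make the free compound sensitive to base and air; the hydroxyls should therefore be released last, under neutral reducing conditions. Ring B is a symmetric 3,5-dihydroxy-4-methoxyphenyl group and poses no problem. The enabling feature is that C5–O and the C4a–C4 bond sit on neighbouring ring A carbons, with the C8a oxygen on the other side of C4a: an aryne spanning C5 and C4a, flanked by C8a–OMe, is polarised to take an oxygen nucleophile at C5 and to leave the carbanion at C4a, where it can capture C4.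

## Retrosynthesis

**23 from 22.** The three benzyl C–O bonds at O8, O3' and O5' are cut. Benzyl is preferred to methyl or silyl masking because hydrogenolysis is neutral and reducing, leaves the two methyl ethers alone, and exposes the hydroquinone only at the very end. The forward step must spare the pyranone C2=C3 bond.

**22 from 21.** The S–O bond of a C5 methanesulfonate is cut. The sulfonate is removed before hydrogenolysis so that base never meets the free hydroquinone. It is removed after C3 is oxygenated, because the flavonol enolate shields C2 from hydroxide better than the 3-iodide would.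

**21 from 19 (through boronate 20).** The C3–O bond is cut back to a C3–I bond. Direct C3–H oxidation of a flavone is the neighbouring option, but the iodide costs nothing because it is installed by the ring closure itself. The forward step (borylation, then oxidation) must run under weak base only.

**19 from 18.** The O1–C2 and C3–I bonds are cut and a methyl group is restored on O1, giving an open ortho-methoxyaryl ynone. Iodocyclisation is preferred to cyclising a free phenol because it uses the C8a methyl ether directly, so the two oxygens beside C4a never have to be distinguished by selective deprotection. It requires the C5 oxygen to be non-nucleophilic.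

**18 from 17.** The O–S bond is cut. The free C5 phenol of 17 would win any ring closure onto the alkyne, so it is capped by the fastest available O-sulfonylation. A sulfonate is chosen over an ether because its oxygen cannot take part in the iodocyclisation.

**17 from 8 and 15 (through aryne 16).** C5–O and C4a–C4 are cut together: insertion of an aryne into the C–O bond of the arylpropiolic acid. A Friedel–Crafts or Fries acylation of phenol 4 would make the same C4a–C4 bond, but it needs a Lewis acid that neither the benzyl ethers nor an alkynoyl electrophile tolerate. The precursors are two simple benzenoid pieces of similar size. The forward reaction must be regioselective (oxygen at C5, acyl at C4a) and must stop at the open ynone.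

**8 from 5, 4, 2 and 1.** The C–Si and O–S bonds of the silylaryl triflate go back to bromophenol 5, the C–Br bond to phenol 4, the phenol C–O bond to aldehyde 2 (aryl migration to oxygen), and the benzyl ether to syringaldehyde 1. The symmetry of 1 makes the bromination site unambiguous.

**15 from 13, 12, 11, 10 and 9.** The C–CO2H bond and the alkyne go back to dibromoalkene 13 and aldehyde 12, which comes from ester 10 through alcohol 11; 10 is the dibenzyl ether of commercial ester 9. Everything here is routine homologation.

## Roads not taken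

**Alternative 1:** The cut is C4a–C5, with ring A built last. The precursor would be methyl 4-(benzyloxy)-4-{5-(benzyloxy)-6-[3,5-bis(benzyloxy)-4-methoxyphenyl]-4-oxo-4H-pyran-2-yl}-3-oxobutanoate (A1). Base would generate an enolate extended through the pyranone, whose ring carbon attacks the terminal ester in a Claisen condensation and aromatises to the 5,7-diol A2.
- Merits: the C3 oxygen is present from the start, the 5-OH is free, and only selective 7-O-methylation and hydrogenolysis would separate A2 from 23. That is a shorter endgame than the chosen plan's five steps.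
- Weak points: A1 is a demanding target in itself. Its most acidic site is the methylene between ketone and ester, not the methine that must become nucleophilic, so a dianion is needed. Lactonisation through the enol oxygen and retro-Claisen cleavage compete.
- Comparison: the chosen plan has the longer endgame, but both of its key-step partners come from commodity aromatics in four and five routine steps, and ring A arrives with all oxygens already differentiated.

**Alternative 2:** The cut is C3–C4. The precursor would be the dialdehyde 3,6-bis(benzyloxy)-2-{1-[3,5-bis(benzyloxy)-4-methoxyphenyl]-2-oxoethoxy}-4-methoxybenzaldehyde (A3). A triazolium-derived carbene would turn the aryl aldehyde into an acyl-anion equivalent that adds to the aliphatic aldehyde, closing ring C as the ketol A4.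
- Merits: convergent and mild; C3–OH and C4=O appear in one step; one dehydrogenation and a hydrogenolysis would finish the synthesis.
- Weak points: A3 contains an alpha-aryloxy-alpha-aryl acetaldehyde, which enolises, hydrates and oxidises easily. Making it requires O-alkylation of a phenol flanked on both sides with a secondary benzylic electrophile. The carbene is more likely to engage the aliphatic aldehyde first, so chemoselectivity between the two aldehydes is uncertain. The ring A aldehyde also needs the same oxygen differentiation that the chosen plan gets from aryne polarisation.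
- Comparison: on paper the endgame is shorter than the chosen one. The chosen plan has the more stable intermediates and a symmetric ring A source.

**Alternative 3:** The cut is C2=C3. The precursor would be the acylmethylene phosphorane ester 3,6-bis(benzyloxy)-5-methoxy-2-[(triphenylphosphoranylidene)acetyl]phenyl 3,5-bis(benzyloxy)-4-methoxybenzoate (A5). The stabilised ylide would attack the neighbouring aroyl ester carbonyl in an intramolecular Wittig reaction, expelling Ph3PO and closing ring C to flavone A6.
- Merits: this ring closure is well established and neutral, and O1 is fixed from the start, so no capping problem arises. As a ring-forming step it is probably more reliable than an aryne insertion that must be stopped at the open ynone.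
- Weak points: A5 needs a ring A ketone in which the future O1 is a free phenol while O5 and O8 are benzylated. That is a selective-protection problem on a tetra-oxygenated benzene. The ylide comes from an alpha-bromoketone on a ring that itself brominates easily. A6 also lacks the C3 oxygen, so a separate C3 hydroxylation is needed.
- Comparison: the chosen plan offers a four-step ring A partner from symmetric syringaldehyde, uses the methyl ether itself as the ring-closing oxygen, and delivers a C3 handle from the ring closure.

Key step: step 10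

Remark on the chemistry: ring positions of all intermediates are referred to by the flavone position they become (O1, C2–C4, C4a, C5–C8, C8a; ring B primed), and 1 and 9 are taken as purchasable.

## Route

Step 1
Reactants: 1 syringaldehyde (4-hydroxy-3,5-dimethoxybenzaldehyde)
Product: 2 4-(benzyloxy)-3,5-dimethoxybenzaldehyde
Conditions: BnBr, K2CO3, DMF, 60 °C
Reagents that add atoms: benzyl bromide, BrCc1ccccc1
Why: Williamson O-benzylation of the only phenol; benzyl is the one ether that leaves by hydrogenolysis at the end while the methyl ethers stay.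

Step 2
Reactants: 2 4-(benzyloxy)-3,5-dimethoxybenzaldehyde
Product: 4 4-(benzyloxy)-3,5-dimethoxyphenol, via aryl formate 3 (not isolated)
Conditions: mCPBA, CH2Cl2, 0 °C → rt; then K2CO3 (cat.), MeOH, rt
Reagents that add atoms: 3-chloroperoxybenzoic acid, O=C(OO)c1cccc(Cl)c1
Why: Baeyer–Villiger (Dakin-type) oxidation; the electron-rich aryl group migrates to oxygen to give formate 3, which is transesterified to the phenol whose oxygen later leaves as triflate.

Step 3
Reactants: 4 4-(benzyloxy)-3,5-dimethoxyphenol
Product: 5 4-(benzyloxy)-2-bromo-3,5-dimethoxyphenol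
Conditions: NBS (1.0 equiv), CH2Cl2, −78 → 0 °C
Reagents that add atoms: N-bromosuccinimide, O=C1CCC(=O)N1Br
Why: electrophilic aromatic bromination ortho to the phenol; the two open positions are equivalent by symmetry, so cold monobromination fixes the future C4a.

Step 4
Reactants: 5 4-(benzyloxy)-2-bromo-3,5-dimethoxyphenol
Product: 8 4-(benzyloxy)-3,5-dimethoxy-2-(trimethylsilyl)phenyl trifluoromethanesulfonate, via trimethylsilyl ether 6 (not isolated), via lithium 2-silylphenoxide 7 (not isolated)
Conditions: HMDS, THF, 70 °C, evaporate; n-BuLi, THF, −100 °C; Tf2O, −100 °C → rt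
Reagents that add atoms: hexamethyldisilazane, C[Si](C)(C)N[Si](C)(C)C; trifluoromethanesulfonic anhydride, O=S(=O)(OS(=O)(=O)C(F)(F)F)C(F)(F)F
Why: O-silylation, bromine–lithium exchange, anionic 1,3 O→C silyl shift (retro-Brook rearrangement) and O-triflation of the lithium phenoxide, the standard one-flask route to ortho-silylaryl triflates; exchange at −100 °C outruns benzylic metalation.

Step 5
Reactants: 9 methyl 3,5-dihydroxy-4-methoxybenzoate
Product: 10 methyl 3,5-bis(benzyloxy)-4-methoxybenzoate
Conditions: BnBr (2.3 equiv), K2CO3, DMF, 60 °C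
Reagents that add atoms: benzyl bromide, BrCc1ccccc1
Why: double Williamson etherification of the two equivalent phenols; the ester is inert to carbonate in DMF.

Step 6
Reactants: 10 methyl 3,5-bis(benzyloxy)-4-methoxybenzoate
Product: 11 [3,5-bis(benzyloxy)-4-methoxyphenyl]methanol
Conditions: LiAlH4, THF, 0 °C
Reagents that add atoms: none
Why: hydride reduction of the ester to the benzylic alcohol; aryl ethers are untouched.

Step 7
Reactants: 11 [3,5-bis(benzyloxy)-4-methoxyphenyl]methanol
Product: 12 3,5-bis(benzyloxy)-4-methoxybenzaldehyde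
Conditions: MnO2, CH2Cl2, rt
Reagents that add atoms: none
Why: MnO2 oxidises the benzylic alcohol selectively to the aldehyde without over-oxidation.

Step 8
Reactants: 12 3,5-bis(benzyloxy)-4-methoxybenzaldehyde
Product: 13 1,3-bis(benzyloxy)-5-(2,2-dibromoethenyl)-2-methoxybenzene
Conditions: CBr4, PPh3, CH2Cl2, 0 °C
Reagents that add atoms: carbon tetrabromide, BrC(Br)(Br)Br
Why: first stage of the Corey–Fuchs homologation; the ylide formed from PPh3 and CBr4 dibromomethylenates the aldehyde.

Step 9
Reactants: 13 1,3-bis(benzyloxy)-5-(2,2-dibromoethenyl)-2-methoxybenzene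
Product: 15 3-[3,5-bis(benzyloxy)-4-methoxyphenyl]prop-2-ynoic acid, via lithium acetylide 14 (not isolated)
Conditions: n-BuLi (2.2 equiv), THF, −78 °C; CO2; 1 M HCl
Reagents that add atoms: carbon dioxide, O=C=O
Why: second stage of the Corey–Fuchs sequence; bromine–lithium exchange, 1,2-shift and deprotonation give acetylide 14, which CO2 carboxylates; benzyl ethers survive n-BuLi at −78 °C.

Step 10
Reactants: 8 4-(benzyloxy)-3,5-dimethoxy-2-(trimethylsilyl)phenyl trifluoromethanesulfonate; 15 3-[3,5-bis(benzyloxy)-4-methoxyphenyl]prop-2-ynoic acid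
Product: 17 1-[3-(benzyloxy)-6-hydroxy-2,4-dimethoxyphenyl]-3-[3,5-bis(benzyloxy)-4-methoxyphenyl]prop-2-yn-1-one, via aryne 16 (not isolated)
Conditions: 15 (1.5 equiv), NaH (1.5 equiv), THF, 0 °C → rt; KF, 18-crown-6, then 8 (1.0 equiv) added over 3 h, THF, 40 °C; AcOH, −78 °C
Reagents that add atoms: none
Why: Fluoride removes the silyl group of 8 and triflate departs, giving aryne 16. The carboxylate oxygen of 15 adds to the aryne carbon remote from the flanking methoxy group (future C5), because the inductively withdrawing C8a–OMe distorts the aryne and stabilises charge at the adjacent carbon (future C4a); C5 is also the unhindered terminus. The C4a aryl anion then attacks the ester carbonyl through a four-membered alkoxide that opens to the C5 phenoxide, a net insertion into the acid C–O bond (anionic Fries-type 1,3-acyl shift); the closest known reaction type is the fluoride-induced insertion of arynes into carboxylic acid C–O bonds giving ortho-hydroxyaryl ketones. No ring closes and no stereocentre forms. Three selectivities are needed: regiochemistry (secured by the C8a methoxy group as above), acyl shift in preference to protonation of the aryl anion, and survival of the ynone beside the new phenoxide. Pre-forming the carboxylate with NaH leaves no proton donor in the flask, so the aryl anion can only undergo the acyl shift and forcing temperatures are not needed. The same proton-free medium gives the 6-endo oxa-Michael adduct (a C3 vinyl anion) nothing to discharge it, so that addition should stay reversible until the cold acid quench converts the phenoxide into the hydrogen-bonded phenol 17; run hot with the free acid, such insertions are known to carry conjugated acids on to chromanones and flavones, which here would give the wrong 6-benzyloxy-5,7-dimethoxy isomer. Excess carboxylate and slow addition of 8 keep the aryne from O-arylating the product, and the surplus 15 is recovered by bicarbonate extraction.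

Step 11
Reactants: 17 1-[3-(benzyloxy)-6-hydroxy-2,4-dimethoxyphenyl]-3-[3,5-bis(benzyloxy)-4-methoxyphenyl]prop-2-yn-1-one
Product: 18 4-(benzyloxy)-2-{3-[3,5-bis(benzyloxy)-4-methoxyphenyl]prop-2-ynoyl}-3,5-dimethoxyphenyl methanesulfonate
Conditions: MsCl, Et3N, CH2Cl2, −40 → 0 °C
Reagents that add atoms: methanesulfonyl chloride, CS(=O)(=O)Cl
Why: O-sulfonylation through sulfene, which traps the phenol within minutes at low temperature, faster than amine-mediated oxa-Michael closure; the sulfonate oxygen is non-nucleophilic and inert to ICl and to zerovalent palladium with dppf.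

Step 12
Reactants: 18 4-(benzyloxy)-2-{3-[3,5-bis(benzyloxy)-4-methoxyphenyl]prop-2-ynoyl}-3,5-dimethoxyphenyl methanesulfonate
Product: 19 8-(benzyloxy)-2-[3,5-bis(benzyloxy)-4-methoxyphenyl]-3-iodo-7-methoxy-4-oxo-4H-chromen-5-yl methanesulfonate
Conditions: ICl (1.2 equiv), CH2Cl2, −78 °C; aq. Na2S2O3
Reagents that add atoms: iodine monochloride, ClI
Why: electrophilic iodocyclisation of an ortho-methoxyaryl ynone; ICl activates the alkyne, the C8a methoxy oxygen attacks 6-endo at C2, and chloride removes the methyl group from the oxonium ion as MeCl, so ring C closes through the intended oxygen and C3 emerges as an alkenyl iodide.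

Step 13
Reactants: 19 8-(benzyloxy)-2-[3,5-bis(benzyloxy)-4-methoxyphenyl]-3-iodo-7-methoxy-4-oxo-4H-chromen-5-yl methanesulfonate
Product: 21 8-(benzyloxy)-2-[3,5-bis(benzyloxy)-4-methoxyphenyl]-3-hydroxy-7-methoxy-4-oxo-4H-chromen-5-yl methanesulfonate, via C3 boronate 20 (not isolated)
Conditions: B2pin2, Pd(dppf)Cl2 (5 mol %), KOAc, 1,4-dioxane, 80 °C; then NaBO3·4H2O, THF/H2O, rt
Reagents that add atoms: bis(pinacolato)diboron, CC1(C)OB(OC1(C)C)B1OC(C)(C)C(C)(C)O1 (boryl group of 20 only); sodium perborate, [Na+].[Na+].O[B-]1(O)OO[B-](O)(O)OO1 (the C3 oxygen)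
Why: Miyaura borylation of the alkenyl iodide (3-iodochromones are established partners in palladium cross-coupling) followed by oxidative C–B cleavage; acetate and perborate are the only bases, which the pyranone and the mesylate tolerate.

Step 14
Reactants: 21 8-(benzyloxy)-2-[3,5-bis(benzyloxy)-4-methoxyphenyl]-3-hydroxy-7-methoxy-4-oxo-4H-chromen-5-yl methanesulfonate
Product: 22 8-(benzyloxy)-2-[3,5-bis(benzyloxy)-4-methoxyphenyl]-3,5-dihydroxy-7-methoxy-4H-chromen-4-one
Conditions: KOH (2 M aq.), 1,4-dioxane, 50 °C, argon; then 1 M HCl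
Reagents that add atoms: none
Why: hydroxide cleaves the aryl sulfonate at sulfur (or by sulfene elimination) and releases the C5 phenoxide; the flavonol is present as its enolate, which shields C2, and C8 is still benzylated so no hydroquinone meets base.

Step 15
Reactants: 22 8-(benzyloxy)-2-[3,5-bis(benzyloxy)-4-methoxyphenyl]-3,5-dihydroxy-7-methoxy-4H-chromen-4-one
Product: 23 2-(3,5-dihydroxy-4-methoxyphenyl)-3,5,8-trihydroxy-7-methoxy-4H-chromen-4-one
Conditions: H2 (1 atm), Pd/C (10%), EtOAc/MeOH, rt; filtration under argon
Reagents that add atoms: none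
Why: hydrogenolysis of the three benzyl ethers under neutral conditions; methyl ethers and the pyranone C2=C3 bond are untouched, and the hydroquinone is released only in a reducing medium.

## Compound list

1 | syringaldehyde (4-hydroxy-3,5-dimethoxybenzaldehyde) | COc1cc(C=O)cc(OC)c1O | starting material
2 | 4-(benzyloxy)-3,5-dimethoxybenzaldehyde | COc1cc(C=O)cc(OC)c1OCc1ccccc1 | intermediate
3 | 4-(benzyloxy)-3,5-dimethoxyphenyl formate | COc1cc(OC=O)cc(OC)c1OCc1ccccc1 | intermediate (not isolated)
4 | 4-(benzyloxy)-3,5-dimethoxyphenol | COc1cc(O)cc(OC)c1OCc1ccccc1 | intermediate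
5 | 4-(benzyloxy)-2-bromo-3,5-dimethoxyphenol | COc1cc(O)c(Br)c(OC)c1OCc1ccccc1 | intermediate
6 | [4-(benzyloxy)-2-bromo-3,5-dimethoxyphenoxy]trimethylsilane | COc1cc(O[Si](C)(C)C)c(Br)c(OC)c1OCc1ccccc1 | intermediate (not isolated)
7 | lithium 4-(benzyloxy)-3,5-dimethoxy-2-(trimethylsilyl)phenoxide | [Li+].COc1cc([O-])c([Si](C)(C)C)c(OC)c1OCc1ccccc1 | intermediate (not isolated)
8 | 4-(benzyloxy)-3,5-dimethoxy-2-(trimethylsilyl)phenyl trifluoromethanesulfonate | COc1cc(OS(=O)(=O)C(F)(F)F)c([Si](C)(C)C)c(OC)c1OCc1ccccc1 | intermediate
9 | methyl 3,5-dihydroxy-4-methoxybenzoate | COC(=O)c1cc(O)c(OC)c(O)c1 | starting material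
10 | methyl 3,5-bis(benzyloxy)-4-methoxybenzoate | COC(=O)c1cc(OCc2ccccc2)c(OC)c(OCc2ccccc2)c1 | intermediate
11 | [3,5-bis(benzyloxy)-4-methoxyphenyl]methanol | COc1c(OCc2ccccc2)cc(CO)cc1OCc1ccccc1 | intermediate
12 | 3,5-bis(benzyloxy)-4-methoxybenzaldehyde | COc1c(OCc2ccccc2)cc(C=O)cc1OCc1ccccc1 | intermediate
13 | 1,3-bis(benzyloxy)-5-(2,2-dibromoethenyl)-2-methoxybenzene | COc1c(OCc2ccccc2)cc(C=C(Br)Br)cc1OCc1ccccc1 | intermediate
14 | {[3,5-bis(benzyloxy)-4-methoxyphenyl]ethynyl}lithium | [Li]C#Cc1cc(OCc2ccccc2)c(OC)c(OCc2ccccc2)c1 | intermediate (not isolated)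
15 | 3-[3,5-bis(benzyloxy)-4-methoxyphenyl]prop-2-ynoic acid | COc1c(OCc2ccccc2)cc(C#CC(=O)O)cc1OCc1ccccc1 | intermediate
16 | 4-(benzyloxy)-3,5-dimethoxybenzyne (1,2-didehydrobenzene with OMe at C3 and C5, OBn at C4) | COC1=C(OCc2ccccc2)C(OC)=CC#C1 | intermediate (not isolated)
17 | 1-[3-(benzyloxy)-6-hydroxy-2,4-dimethoxyphenyl]-3-[3,5-bis(benzyloxy)-4-methoxyphenyl]prop-2-yn-1-one | COc1cc(O)c(C(=O)C#Cc2cc(OCc3ccccc3)c(OC)c(OCc3ccccc3)c2)c(OC)c1OCc1ccccc1 | intermediate
18 | 4-(benzyloxy)-2-{3-[3,5-bis(benzyloxy)-4-methoxyphenyl]prop-2-ynoyl}-3,5-dimethoxyphenyl methanesulfonate | COc1cc(OS(C)(=O)=O)c(C(=O)C#Cc2cc(OCc3ccccc3)c(OC)c(OCc3ccccc3)c2)c(OC)c1OCc1ccccc1 | intermediate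
19 | 8-(benzyloxy)-2-[3,5-bis(benzyloxy)-4-methoxyphenyl]-3-iodo-7-methoxy-4-oxo-4H-chromen-5-yl methanesulfonate | COc1cc(OS(C)(=O)=O)c2c(=O)c(I)c(-c3cc(OCc4ccccc4)c(OC)c(OCc4ccccc4)c3)oc2c1OCc1ccccc1 | intermediate
20 | 8-(benzyloxy)-2-[3,5-bis(benzyloxy)-4-methoxyphenyl]-7-methoxy-4-oxo-3-(4,4,5,5-tetramethyl-1,3,2-dioxaborolan-2-yl)-4H-chromen-5-yl methanesulfonate | COc1cc(OS(C)(=O)=O)c2c(=O)c(B3OC(C)(C)C(C)(C)O3)c(-c3cc(OCc4ccccc4)c(OC)c(OCc4ccccc4)c3)oc2c1OCc1ccccc1 | intermediate (not isolated)
21 | 8-(benzyloxy)-2-[3,5-bis(benzyloxy)-4-methoxyphenyl]-3-hydroxy-7-methoxy-4-oxo-4H-chromen-5-yl methanesulfonate | COc1cc(OS(C)(=O)=O)c2c(=O)c(O)c(-c3cc(OCc4ccccc4)c(OC)c(OCc4ccccc4)c3)oc2c1OCc1ccccc1 | intermediate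
22 | 8-(benzyloxy)-2-[3,5-bis(benzyloxy)-4-methoxyphenyl]-3,5-dihydroxy-7-methoxy-4H-chromen-4-one | COc1cc(O)c2c(=O)c(O)c(-c3cc(OCc4ccccc4)c(OC)c(OCc4ccccc4)c3)oc2c1OCc1ccccc1 | intermediate
23 | 2-(3,5-dihydroxy-4-methoxyphenyl)-3,5,8-trihydroxy-7-methoxy-4H-chromen-4-one | COc1cc(O)c2c(=O)c(O)c(-c3cc(O)c(OC)c(O)c3)oc2c1O | target

## Step count and least certain steps

Total: 15 steps. Longest linear sequence: 11 steps (9 to 23, steps 5–15); the ring A branch (1 to 8) adds 4 steps.

**Step 10 (key step).** The most likely failure is conjugate addition of the new C5 phenoxide to the ynone before the quench, which would fuse ring C on the wrong oxygen. The phenoxide is held next to a good Michael acceptor for hours, and traces of proton donors or the fluorosilane by-product can discharge the C3 anion and make the closure irreversible. Protonation of the aryl anion (simple O-arylation to an aryl ester) and O-arylation of the product by a second aryne are the next most likely losses. The fallback makes the C4a–C4 bond by carbonyl addition with the C5 oxygen masked throughout. It sets out from 5 and 13 and returns at 17.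
- 5 is converted with MOMCl and i-Pr2NEt into 4-(benzyloxy)-2-bromo-3,5-dimethoxy-1-(methoxymethoxy)benzene F1.
- Acetylide 14, made from 13 as in step 9, is formylated with DMF to 3-[3,5-bis(benzyloxy)-4-methoxyphenyl]prop-2-ynal F2.
- Bromine–lithium exchange on F1 (n-BuLi, THF, −78 °C) and addition to F2 should give racemic 1-[3-(benzyloxy)-2,4-dimethoxy-6-(methoxymethoxy)phenyl]-3-[3,5-bis(benzyloxy)-4-methoxyphenyl]prop-2-yn-1-ol F3.
- MnO2 oxidises F3 to 1-[3-(benzyloxy)-2,4-dimethoxy-6-(methoxymethoxy)phenyl]-3-[3,5-bis(benzyloxy)-4-methoxyphenyl]prop-2-yn-1-one F4, and HCl in MeOH/THF removes the acetal to give 17.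

**Step 12.** The most likely failure is electrophilic iodination of the alkoxy-rich rings (C2'/C6' of ring B, C6 of ring A) in competition with activation of the electron-poor alkyne, since ICl is also a strong aromatic iodinating agent. The fallback closes ring C without an electrophilic halogen. It sets out from 18 and returns at 21, bypassing 19 and 20.
- BCl3 (1.1 equiv, CH2Cl2, −78 °C) should cleave, by chelation to the ketone, the only methyl ether ortho to it, giving 4-(benzyloxy)-2-{3-[3,5-bis(benzyloxy)-4-methoxyphenyl]prop-2-ynoyl}-3-hydroxy-5-methoxyphenyl methanesulfonate F5.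
- K2CO3 in acetone then closes ring C by 6-endo oxa-Michael addition through the correct oxygen, giving 8-(benzyloxy)-2-[3,5-bis(benzyloxy)-4-methoxyphenyl]-7-methoxy-4-oxo-4H-chromen-5-yl methanesulfonate F6.
- Dimethyldioxirane epoxidises C2=C3 to the racemic 2,3-epoxide of that flavone, 3-(benzyloxy)-1a-[3,5-bis(benzyloxy)-4-methoxyphenyl]-4-methoxy-7-oxo-1a,7a-dihydro-7H-oxireno[2,3-b]chromen-6-yl methanesulfonate F7, which brief treatment with TsOH opens to flavonol 21.

**Step 13.** The most likely failure is loss of the C3 substituent by protodeiodination or protodeboronation, because C3 is tetrasubstituted, flanked on both sides, and alpha to the carbonyl. The fallback forms C3–O directly by copper catalysis. It sets out from 19 and returns at 23.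
- Benzyl alcohol, CuI, 3,4,7,8-tetramethyl-1,10-phenanthroline and Cs2CO3 in toluene at 80 °C (Ullmann-type coupling of an alkenyl iodide with an alcohol) should give 3,8-bis(benzyloxy)-2-[3,5-bis(benzyloxy)-4-methoxyphenyl]-7-methoxy-4-oxo-4H-chromen-5-yl methanesulfonate F8.
- KOH in aqueous dioxane removes the sulfonate to give 3,8-bis(benzyloxy)-2-[3,5-bis(benzyloxy)-4-methoxyphenyl]-5-hydroxy-7-methoxy-4H-chromen-4-one F9.
- Hydrogenolysis of the four benzyl ethers as in step 15 gives 23.

**Step 4.** The most likely failure is incomplete O→C silyl migration or quenching of the aryllithium, aggravated by competing benzylic metalation, because the lithiated carbon is crowded between two oxygens. The fallback replaces halogen–metal exchange by directed ortho-metalation and makes step 3 unnecessary. It sets out from 4 and returns at 8.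
- Isopropyl isocyanate converts 4 into 4-(benzyloxy)-3,5-dimethoxyphenyl N-(propan-2-yl)carbamate F10.
- N-silylation in the flask (TBSOTf, TMEDA), lithiation between the carbamate and methoxy oxygens (n-BuLi, −78 °C) and Me3SiCl should give 4-(benzyloxy)-3,5-dimethoxy-2-(trimethylsilyl)phenyl N-(propan-2-yl)carbamate F11.
- Et2NH and DBU cleave the carbamate, and PhNTf2 triflates the phenoxide to give 8.

**Step 15.** The most likely failure is aerial oxidation of the freed 5,8-hydroquinone to the quinone during filtration and concentration, or stalled debenzylation through catalyst poisoning by traces of sulfur or iodide from earlier steps. The fallback sets out from 22 and ends at 23 without a new intermediate: Lewis-acid debenzylation with BCl3 and pentamethylbenzene as cation scavenger in CH2Cl2 at −78 °C, with acidic work-up under argon.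

## Further compounds

F1 | step 10 | 4-(benzyloxy)-2-bromo-3,5-dimethoxy-1-(methoxymethoxy)benzene | COCOc1cc(OC)c(OCc2ccccc2)c(OC)c1Br
F2 | step 10 | 3-[3,5-bis(benzyloxy)-4-methoxyphenyl]prop-2-ynal | COc1c(OCc2ccccc2)cc(C#CC=O)cc1OCc1ccccc1
F3 | step 10 | 1-[3-(benzyloxy)-2,4-dimethoxy-6-(methoxymethoxy)phenyl]-3-[3,5-bis(benzyloxy)-4-methoxyphenyl]prop-2-yn-1-ol (racemic) | COCOc1cc(OC)c(OCc2ccccc2)c(OC)c1C(O)C#Cc1cc(OCc2ccccc2)c(OC)c(OCc2ccccc2)c1
F4 | step 10 | 1-[3-(benzyloxy)-2,4-dimethoxy-6-(methoxymethoxy)phenyl]-3-[3,5-bis(benzyloxy)-4-methoxyphenyl]prop-2-yn-1-one | COCOc1cc(OC)c(OCc2ccccc2)c(OC)c1C(=O)C#Cc1cc(OCc2ccccc2)c(OC)c(OCc2ccccc2)c1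
F5 | step 12 | 4-(benzyloxy)-2-{3-[3,5-bis(benzyloxy)-4-methoxyphenyl]prop-2-ynoyl}-3-hydroxy-5-methoxyphenyl methanesulfonate | COc1cc(OS(C)(=O)=O)c(C(=O)C#Cc2cc(OCc3ccccc3)c(OC)c(OCc3ccccc3)c2)c(O)c1OCc1ccccc1
F6 | step 12 | 8-(benzyloxy)-2-[3,5-bis(benzyloxy)-4-methoxyphenyl]-7-methoxy-4-oxo-4H-chromen-5-yl methanesulfonate | COc1cc(OS(C)(=O)=O)c2c(=O)cc(-c3cc(OCc4ccccc4)c(OC)c(OCc4ccccc4)c3)oc2c1OCc1ccccc1
F7 | step 12 | 3-(benzyloxy)-1a-[3,5-bis(benzyloxy)-4-methoxyphenyl]-4-methoxy-7-oxo-1a,7a-dihydro-7H-oxireno[2,3-b]chromen-6-yl methanesulfonate (racemic, cis-fused oxirane) | COc1cc(OS(C)(=O)=O)c2c(c1OCc1ccccc1)OC1(c3cc(OCc4ccccc4)c(OC)c(OCc4ccccc4)c3)OC1C2=O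
F8 | step 13 | 3,8-bis(benzyloxy)-2-[3,5-bis(benzyloxy)-4-methoxyphenyl]-7-methoxy-4-oxo-4H-chromen-5-yl methanesulfonate | COc1cc(OS(C)(=O)=O)c2c(=O)c(OCc3ccccc3)c(-c3cc(OCc4ccccc4)c(OC)c(OCc4ccccc4)c3)oc2c1OCc1ccccc1
F9 | step 13 | 3,8-bis(benzyloxy)-2-[3,5-bis(benzyloxy)-4-methoxyphenyl]-5-hydroxy-7-methoxy-4H-chromen-4-one | COc1cc(O)c2c(=O)c(OCc3ccccc3)c(-c3cc(OCc4ccccc4)c(OC)c(OCc4ccccc4)c3)oc2c1OCc1ccccc1
F10 | step 4 | 4-(benzyloxy)-3,5-dimethoxyphenyl N-(propan-2-yl)carbamate | COc1cc(OC(=O)NC(C)C)cc(OC)c1OCc1ccccc1
F11 | step 4 | 4-(benzyloxy)-3,5-dimethoxy-2-(trimethylsilyl)phenyl N-(propan-2-yl)carbamate | COc1cc(OC(=O)NC(C)C)c([Si](C)(C)C)c(OC)c1OCc1ccccc1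
F0 | step 15 | none | none
A1 | alternative 1 | methyl 4-(benzyloxy)-4-{5-(benzyloxy)-6-[3,5-bis(benzyloxy)-4-methoxyphenyl]-4-oxo-4H-pyran-2-yl}-3-oxobutanoate (racemic) | COC(=O)CC(=O)C(OCc1ccccc1)c1cc(=O)c(OCc2ccccc2)c(-c2cc(OCc3ccccc3)c(OC)c(OCc3ccccc3)c2)o1
A2 | alternative 1 | 3,8-bis(benzyloxy)-2-[3,5-bis(benzyloxy)-4-methoxyphenyl]-5,7-dihydroxy-4H-chromen-4-one | Oc1cc(O)c2c(=O)c(OCc3ccccc3)c(-c3cc(OCc4ccccc4)c(OC)c(OCc4ccccc4)c3)oc2c1OCc1ccccc1
A3 | alternative 2 | 3,6-bis(benzyloxy)-2-{1-[3,5-bis(benzyloxy)-4-methoxyphenyl]-2-oxoethoxy}-4-methoxybenzaldehyde (racemic) | COc1cc(OCc2ccccc2)c(C=O)c(OC(C=O)c2cc(OCc3ccccc3)c(OC)c(OCc3ccccc3)c2)c1OCc1ccccc1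
A4 | alternative 2 | 5,8-bis(benzyloxy)-2-[3,5-bis(benzyloxy)-4-methoxyphenyl]-3-hydroxy-7-methoxychroman-4-one (stereoisomer mixture) | COc1cc(OCc2ccccc2)c2c(c1OCc1ccccc1)OC(c1cc(OCc3ccccc3)c(OC)c(OCc3ccccc3)c1)C(O)C2=O
A5 | alternative 3 | 3,6-bis(benzyloxy)-5-methoxy-2-[(triphenylphosphoranylidene)acetyl]phenyl 3,5-bis(benzyloxy)-4-methoxybenzoate | COc1cc(OCc2ccccc2)c(C(=O)C=P(c2ccccc2)(c2ccccc2)c2ccccc2)c(OC(=O)c2cc(OCc3ccccc3)c(OC)c(OCc3ccccc3)c2)c1OCc1ccccc1
A6 | alternative 3 | 5,8-bis(benzyloxy)-2-[3,5-bis(benzyloxy)-4-methoxyphenyl]-7-methoxy-4H-chromen-4-one | COc1cc(OCc2ccccc2)c2c(=O)cc(-c3cc(OCc4ccccc4)c(OC)c(OCc4ccccc4)c3)oc2c1OCc1ccccc1
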